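## Retrosynthetic overview

- **Numbering:** ring B–C7–C8–C9 and syringyl–C7'–C8'–C9' are joined at C8–C8' and bridged by C7–O–C9' (ring 1) and C7'–O–C9 (ring 2). The side chain is ring A–C7''–C8''–C9'' with C8''–O–C4 of ring B.
- **Feature used:** ring 1 (C7–O–C9'–C8'–C8) is a 2-aryltetrahydrofuran. Its O–C9'–C8'–C7' part is the skeleton of ring-opened 2-vinyloxirane, and its C7–C8(–C9) part is a benzylidene malonate. C7–O and C8–C8' are therefore made together in one palladium-catalysed [3+2] step from the racemic epoxide.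
- **Side chain (cut first):** C7''–C8'' comes from an auxiliary-controlled glycolate aldol on the ring B aryloxyacetyl imide, and O–C8'' from phenol alkylation. The syn aldol gives the threo series but the target is erythro (7''R,8''S), so C7'' is inverted afterwards.
- **Ring 2:** C7'–aryl comes from Friedel–Crafts arylation of the bicyclic lactol with 2,6-dimethoxyphenol. The lactol comes from the C9 alcohol and the C7' aldehyde (the ozonised vinyl group). C8 is set on loss of the second ester.
- **Order of ring formation:** ring 1 (step 3), then ring 2 (step 6), then the syringyl group, then the side chain.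

Key step: step 3

Assumption: the hand of the bisphosphine in step 3 is inferred from its behaviour with this epoxide and heteroatom nucleophiles; if a first run shows the antipode of 6, the (R,R)-ligand is used and nothing else changes.

## Route

Step 1
Reactants: 1 vanillin
Product: 2 4-(benzyloxy)-3-methoxybenzaldehyde
Conditions: BnBr, K2CO3, DMF, rt
Reagents that add atoms: benzyl bromide, BrCc1ccccc1
Why: Williamson etherification of the phenoxide (SN2) masks the ring B phenol with a group that is stable up to step 9, and the same aldehyde later serves as the ring A building block in step 12.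

Step 2
Reactants: 2 4-(benzyloxy)-3-methoxybenzaldehyde; 3 dimethyl malonate
Product: 4 dimethyl 2-[4-(benzyloxy)-3-methoxybenzylidene]malonate
Conditions: piperidine (cat.), AcOH (cat.), toluene, reflux, Dean–Stark
Reagents that add atoms: none
Why: Knoevenagel condensation driven by azeotropic removal of water, with no alkene geometry issue because the malonate carbon carries two identical esters.

Step 3
Reactants: 4 dimethyl 2-[4-(benzyloxy)-3-methoxybenzylidene]malonate; 5 racemic 2-vinyloxirane
Product: 6 dimethyl (2S,4S)-2-[4-(benzyloxy)-3-methoxyphenyl]-4-vinyltetrahydrofuran-3,3-dicarboxylate (aryl and vinyl trans)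
Conditions: Pd2(dba)3·CHCl3 (2.5 mol %), (S,S)-DACH-naphthyl bisphosphine {N,N'-[(1S,2S)-cyclohexane-1,2-diyl]bis[2-(diphenylphosphanyl)-1-naphthamide], 7.5 mol %}, CH2Cl2, 0 °C to rt, 5 (1.5 equiv) added slowly
Reagents that add atoms: none
Why: Zerovalent palladium ionises the strained allylic C–O bond of both enantiomers of 5, and the resulting palladium-bound allyl alkoxide zwitterions interconvert through a sigma-allyl form at the unsubstituted CH2 end faster than they are consumed, so the racemate is drained through one diastereomeric complex. The alkoxide adds in a reversible oxa-Michael step to the benzylidene carbon of 4 (bond C7–O), and the malonate carbanion thus formed attacks the internal allyl carbon on the face away from the metal (bond C8–C8'), which closes ring 1 in a 5-exo allylic alkylation and returns the catalyst. The closest known reaction type is the palladium-catalysed formal [3+2] cycloaddition of vinyl epoxides or vinylethylene carbonates with doubly activated alkenes, of which enantioselective cases with nitroalkenes, enones and nitroacrylates are known. C8' is fixed by the chiral pocket of the bisphosphine in the irreversible C–C bond formation, and C7 is fixed in the same event because, under Curtin–Hammett conditions, only the oxa-Michael adduct that holds the aryl group on the ring face opposite to the bulky ligated allyl residue closes quickly, which should leave aryl and vinyl trans. The step needs attack at the internal and not the terminal allyl carbon, which the three-atom tether secures (five- against seven-membered ring), and conjugate addition in preference to ester exchange or epoxide isomerisation, which the two esters on C8 and the slow addition of 5 secure.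

Step 4
Reactants: 6 dimethyl (2S,4S)-2-[4-(benzyloxy)-3-methoxyphenyl]-4-vinyltetrahydrofuran-3,3-dicarboxylate
Product: 7 methyl (2R,3R,4S)-2-[4-(benzyloxy)-3-methoxyphenyl]-4-vinyltetrahydrofuran-3-carboxylate (2,3-trans and 3,4-cis)
Conditions: LiCl, H2O, DMSO, 150 °C
Reagents that add atoms: none
Why: Krapcho dealkoxycarbonylation, in which chloride demethylates one ester, CO2 is lost and the C8 ester enolate is protonated reversibly at this temperature, so C8 should settle in the thermodynamic arrangement with the ester trans to the large C7 aryl group and cis to the slim C8' vinyl group (the minor C8 epimer is separated and resubmitted).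

Step 5
Reactants: 7 methyl (2R,3R,4S)-2-[4-(benzyloxy)-3-methoxyphenyl]-4-vinyltetrahydrofuran-3-carboxylate
Product: 8 {(2R,3S,4S)-2-[4-(benzyloxy)-3-methoxyphenyl]-4-vinyltetrahydrofuran-3-yl}methanol
Conditions: LiAlH4, THF, 0 °C
Reagents that add atoms: none
Why: Hydride reduction of the ester to the C9 alcohol, which leaves the isolated alkene, the benzyl ether and the three stereocenters untouched.

Step 6
Reactants: 8 {(2R,3S,4S)-2-[4-(benzyloxy)-3-methoxyphenyl]-4-vinyltetrahydrofuran-3-yl}methanol
Product: 11 (1R,3aS,4R,6aS)-4-[4-(benzyloxy)-3-methoxyphenyl]tetrahydro-1H,3H-furo[3,4-c]furan-1-ol (bicyclic lactol), via secondary ozonide 9 (not isolated), via hydroxy aldehyde 10 (not isolated)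
Conditions: O3, CH2Cl2, −78 °C (Sudan Red 7B end point); Me2S, −78 °C to rt
Reagents that add atoms: ozone, [O-][O+]=O
Why: Ozonolysis with reductive work-up unmasks the C7' aldehyde, which sits cis to the C9 hydroxymethyl group on ring 1 and closes ring 2 at once as the cis-fused hemiacetal (5-exo-trig), while the dye end point spares the electron-rich arenes.

Step 7
Reactants: 11 bicyclic lactol; 12 2,6-dimethoxyphenol
Product: 13 4-{(1R,3aS,4R,6aS)-4-[4-(benzyloxy)-3-methoxyphenyl]tetrahydro-1H,3H-furo[3,4-c]furan-1-yl}-2,6-dimethoxyphenol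
Conditions: 12 (3 equiv), BF3·OEt2 (0.3 equiv), 4 Å MS, CH2Cl2, −40 to 0 °C
Reagents that add atoms: none
Why: Friedel–Crafts-type C-arylation of a cyclic oxocarbenium ion, known from aryl C-glycoside synthesis and from the arylation of furofuran lactols with phenols: the Lewis acid ionises the anomeric C7'–OH far more easily than the C7–O ether, any O-aryl acetal forms reversibly, and the phenol attacks through its unhindered C4 (para to OH) on the convex face of the cis-fused bicycle, which should set C7' with the aryl group exo (R).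

Step 8
Reactants: 13 4-{(1R,3aS,4R,6aS)-4-[4-(benzyloxy)-3-methoxyphenyl]tetrahydro-1H,3H-furo[3,4-c]furan-1-yl}-2,6-dimethoxyphenol
Product: 14 {4-[(1R,3aS,4R,6aS)-4-(4-benzyloxy-3-methoxyphenyl)tetrahydro-1H,3H-furo[3,4-c]furan-1-yl]-2,6-dimethoxyphenoxy}triisopropylsilane
Conditions: TIPSCl, imidazole, DMAP (cat.), DMF, rt to 40 °C
Reagents that add atoms: triisopropylsilyl chloride, CC(C)[Si](Cl)(C(C)C)C(C)C
Why: Silylation of the syringyl phenol with a bulky silyl group that survives hydrogenolysis, carbonate bases, boron enolate chemistry and borohydride, so the two phenols of the core can be told apart.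

Step 9
Reactants: 14 triisopropylsilyl ether
Product: 15 4-[(1R,3aS,4R,6aS)-4-(3,5-dimethoxy-4-triisopropylsilyloxyphenyl)tetrahydro-1H,3H-furo[3,4-c]furan-1-yl]-2-methoxyphenol
Conditions: H2 (1 atm), 10% Pd/C, EtOAc, rt, stopped at full conversion
Reagents that add atoms: none
Why: Catalytic hydrogenolysis of the aryl benzyl ether, which under neutral conditions at 1 atm is faster than cleavage of the cyclic benzylic C–O bonds of the furofuran, frees only the ring B phenol.

Step 10
Reactants: 16 (R)-4-benzyloxazolidin-2-one; 17 bromoacetyl bromide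
Product: 19 (R)-4-benzyl-3-(2-bromoacetyl)oxazolidin-2-one, via lithium oxazolidinide 18 (not isolated)
Conditions: n-BuLi, THF, −78 °C; then 17, −78 to 0 °C
Reagents that add atoms: none
Why: N-acylation of the lithiated oxazolidinone by the acid bromide, which reacts at the acyl carbon much faster than at the CH2Br carbon.

Step 11
Reactants: 15 ring B phenol; 19 (R)-4-benzyl-3-(2-bromoacetyl)oxazolidin-2-one
Product: 20 (R)-4-benzyl-3-(2-{4-[(1R,3aS,4R,6aS)-4-(3,5-dimethoxy-4-triisopropylsilyloxyphenyl)tetrahydro-1H,3H-furo[3,4-c]furan-1-yl]-2-methoxyphenoxy}acetyl)oxazolidin-2-one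
Conditions: K2CO3, acetone, rt
Reagents that add atoms: none
Why: Williamson-type SN2 alkylation of the phenoxide by the highly reactive alpha-bromo imide forms the C4–O–C8'' ether and brings in the auxiliary in one operation under conditions that the aryl silyl ether tolerates.

Step 12
Reactants: 20 aryloxyacetyl imide; 2 4-(benzyloxy)-3-methoxybenzaldehyde
Product: 23 (R)-4-benzyl-3-[(2R,3S)-2-aryloxy-3-(4-benzyloxy-3-methoxyphenyl)-3-hydroxypropanoyl]oxazolidin-2-one (aryloxy as in 20; syn), via boron enolate 21 (not isolated), via boron aldolate 22 (not isolated)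
Conditions: Bu2BOTf, Et3N, CH2Cl2, −78 to 0 °C; 2, −78 to 0 °C; pH 7 buffer, MeOH, 30% H2O2, 0 °C
Reagents that add atoms: none
Why: Evans syn aldol, in which soft enolisation gives the Z boron enolate that reacts through a Zimmerman–Traxler chair on the face left open by the (R)-benzyl group, so C8'' is set in its final sense and C7'' in the syn (threo, 7''S) sense that step 15 corrects.

Step 13
Reactants: 23 syn aldol adduct
Product: 24 threo-(7''S,8''S) 1,3-diol (ring A O-benzyl, syringyl O-TIPS)
Conditions: LiBH4, H2O (1 equiv), THF–Et2O, 0 °C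
Reagents that add atoms: none
Why: Reductive cleavage of the N-acyloxazolidinone with borohydride gives the C9'' alcohol and returns the auxiliary without retro-aldol cleavage or epimerisation at C8''.

Step 14
Reactants: 24 threo diol
Product: 25 threo-(7''S,8''S) 9''-O-tert-butyldimethylsilyl ether
Conditions: TBSCl (1.05 equiv), imidazole, CH2Cl2, 0 °C
Reagents that add atoms: tert-butyldimethylsilyl chloride, CC(C)(C)[Si](C)(C)Cl
Why: Selective silylation of the primary over the hindered secondary benzylic alcohol leaves only the C7'' hydroxyl free and removes any neighbouring acyl participation in the next step.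

Step 15
Reactants: 25 threo silyl ether
Product: 26 erythro-(7''R,8''S) 7''-O-(4-nitrobenzoate)
Conditions: 4-nitrobenzoic acid, PPh3, DIAD, toluene, −20 °C to rt
Reagents that add atoms: 4-nitrobenzoic acid, O=C(O)c1ccc(cc1)[N+](=O)[O-]
Why: Mitsunobu inversion, known for the threo to erythro conversion of protected arylglycerol beta-aryl ethers: the alkoxyphosphonium salt is displaced by the acidic carboxylate in an SN2 reaction, and the low temperature and apolar solvent hold back ionisation of the electron-rich benzylic centre, so C7'' should become R.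

Step 16
Reactants: 26 erythro 4-nitrobenzoate
Product: 27 erythro-(7''R,8''S) alcohol (9''-O-TBS, ring A O-benzyl, syringyl O-TIPS)
Conditions: K2CO3 (0.3 equiv), MeOH–THF, 0 °C
Reagents that add atoms: none
Why: Base-catalysed transesterification of the activated benzoate breaks the acyl–oxygen bond only, so C7'' keeps its configuration, and the benzyl ether on ring A rules out quinone methide formation.

Step 17
Reactants: 27 erythro alcohol
Product: 28 4''-O-benzyl derivative of the target
Conditions: TBAF, AcOH, THF, 0 °C to rt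
Reagents that add atoms: none
Why: Fluoride-induced desilylation removes the alkyl TBS and the aryl TIPS ether together, the acetic acid buffer keeping the medium too mild for any change at the benzylic centres.

Step 18
Reactants: 28 4''-O-benzyl derivative of the target
Product: 29 target
Conditions: H2 (1 atm), 10% Pd/C, EtOAc–EtOH, rt, stopped at full conversion
Reagents that add atoms: none
Why: Catalytic hydrogenolysis of the last aryl benzyl ether under neutral conditions, under which the C7'' benzylic alcohol and the furofuran C–O bonds react much more slowly.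

## Compound list

1 | vanillin | COc1cc(C=O)ccc1O | starting material
2 | 4-(benzyloxy)-3-methoxybenzaldehyde | COc1cc(C=O)ccc1OCc1ccccc1 | intermediate
3 | dimethyl malonate | COC(=O)CC(=O)OC | starting material
4 | dimethyl 2-[4-(benzyloxy)-3-methoxybenzylidene]malonate | COC(=O)C(=Cc1ccc(OCc2ccccc2)c(OC)c1)C(=O)OC | intermediate
5 | racemic 2-vinyloxirane | C=CC1CO1 | starting material
6 | dimethyl (2S,4S)-2-[4-(benzyloxy)-3-methoxyphenyl]-4-vinyltetrahydrofuran-3,3-dicarboxylate | COc1cc([C@@H]2OC[C@@H](C=C)C2(C(=O)OC)C(=O)OC)ccc1OCc1ccccc1 | intermediate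
7 | methyl (2R,3R,4S)-2-[4-(benzyloxy)-3-methoxyphenyl]-4-vinyltetrahydrofuran-3-carboxylate (C7 geometry as in 6; its descriptor changes with the CIP ranks only) | COc1cc([C@@H]2OC[C@@H](C=C)[C@H]2C(=O)OC)ccc1OCc1ccccc1 | intermediate
8 | {(2R,3S,4S)-2-[4-(benzyloxy)-3-methoxyphenyl]-4-vinyltetrahydrofuran-3-yl}methanol | COc1cc([C@@H]2OC[C@@H](C=C)[C@H]2CO)ccc1OCc1ccccc1 | intermediate
9 | secondary ozonide (1,2,4-trioxolane) of 8, not isolated | COc1cc([C@@H]2OC[C@@H](C3OCOO3)[C@H]2CO)ccc1OCc1ccccc1 | intermediate
10 | (3S,4S,5R)-5-[4-(benzyloxy)-3-methoxyphenyl]-4-(hydroxymethyl)tetrahydrofuran-3-carbaldehyde, not isolated | COc1cc([C@@H]2OC[C@@H](C=O)[C@H]2CO)ccc1OCc1ccccc1 | intermediate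
11 | (1R,3aS,4R,6aS)-4-[4-(benzyloxy)-3-methoxyphenyl]tetrahydro-1H,3H-furo[3,4-c]furan-1-ol (anomers equilibrate; exo-OH anomer drawn) | COc1cc([C@@H]2OC[C@@H]3[C@H]2CO[C@H]3O)ccc1OCc1ccccc1 | intermediate
12 | 2,6-dimethoxyphenol | COc1cccc(OC)c1O | starting material
13 | 4-{(1R,3aS,4R,6aS)-4-[4-(benzyloxy)-3-methoxyphenyl]tetrahydro-1H,3H-furo[3,4-c]furan-1-yl}-2,6-dimethoxyphenol | COc1cc([C@@H]2OC[C@@H]3[C@H]2CO[C@H]3c2cc(OC)c(O)c(OC)c2)ccc1OCc1ccccc1 | intermediate
14 | triisopropylsilyl ether of 13 | COc1cc([C@@H]2OC[C@@H]3[C@H]2CO[C@H]3c2cc(OC)c(O[Si](C(C)C)(C(C)C)C(C)C)c(OC)c2)ccc1OCc1ccccc1 | intermediate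
15 | 4-[(1R,3aS,4R,6aS)-4-(3,5-dimethoxy-4-triisopropylsilyloxyphenyl)tetrahydro-1H,3H-furo[3,4-c]furan-1-yl]-2-methoxyphenol | COc1cc([C@@H]2OC[C@@H]3[C@H]2CO[C@H]3c2cc(OC)c(O[Si](C(C)C)(C(C)C)C(C)C)c(OC)c2)ccc1O | intermediate
16 | (R)-4-benzyloxazolidin-2-one | O=C1N[C@H](Cc2ccccc2)CO1 | starting material
17 | bromoacetyl bromide | BrCC(Br)=O | starting material
18 | lithium salt of 16, not isolated | [Li]N1[C@H](Cc2ccccc2)COC1=O | intermediate
19 | (R)-4-benzyl-3-(2-bromoacetyl)oxazolidin-2-one | BrCC(=O)N1[C@H](Cc2ccccc2)COC1=O | intermediate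
20 | (R)-4-benzyl-3-(aryloxyacetyl)oxazolidin-2-one, aryloxy = O-linked 15 | COc1cc([C@@H]2OC[C@@H]3[C@H]2CO[C@H]3c2cc(OC)c(O[Si](C(C)C)(C(C)C)C(C)C)c(OC)c2)ccc1OCC(=O)N1[C@H](Cc2ccccc2)COC1=O | intermediate
21 | (Z)-dibutylboron enolate of 20, not isolated | COc1cc([C@@H]2OC[C@@H]3[C@H]2CO[C@H]3c2cc(OC)c(O[Si](C(C)C)(C(C)C)C(C)C)c(OC)c2)ccc1O/C=C(\OB(CCCC)CCCC)N1[C@H](Cc2ccccc2)COC1=O | intermediate
22 | dibutylboron aldolate of 23, not isolated | COc1cc([C@H](OB(CCCC)CCCC)[C@H](C(=O)N2[C@H](Cc3ccccc3)COC2=O)Oc2ccc([C@@H]3OC[C@@H]4[C@H]3CO[C@H]4c3cc(OC)c(O[Si](C(C)C)(C(C)C)C(C)C)c(OC)c3)cc2OC)ccc1OCc1ccccc1 | intermediate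
23 | syn aldol adduct, (2R,3S)-propanoyl imide of the (R)-auxiliary | COc1cc([C@H](O)[C@H](C(=O)N2[C@H](Cc3ccccc3)COC2=O)Oc2ccc([C@@H]3OC[C@@H]4[C@H]3CO[C@H]4c3cc(OC)c(O[Si](C(C)C)(C(C)C)C(C)C)c(OC)c3)cc2OC)ccc1OCc1ccccc1 | intermediate
24 | threo-(7''S,8''S) diol | COc1cc([C@H](O)[C@H](CO)Oc2ccc([C@@H]3OC[C@@H]4[C@H]3CO[C@H]4c3cc(OC)c(O[Si](C(C)C)(C(C)C)C(C)C)c(OC)c3)cc2OC)ccc1OCc1ccccc1 | intermediate
25 | threo-(7''S,8''S) 9''-O-TBS ether | COc1cc([C@H](O)[C@H](CO[Si](C)(C)C(C)(C)C)Oc2ccc([C@@H]3OC[C@@H]4[C@H]3CO[C@H]4c3cc(OC)c(O[Si](C(C)C)(C(C)C)C(C)C)c(OC)c3)cc2OC)ccc1OCc1ccccc1 | intermediate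
26 | erythro-(7''R,8''S) 7''-O-(4-nitrobenzoate) | COc1cc([C@@H](OC(=O)c2ccc(cc2)[N+](=O)[O-])[C@H](CO[Si](C)(C)C(C)(C)C)Oc2ccc([C@@H]3OC[C@@H]4[C@H]3CO[C@H]4c3cc(OC)c(O[Si](C(C)C)(C(C)C)C(C)C)c(OC)c3)cc2OC)ccc1OCc1ccccc1 | intermediate
27 | erythro-(7''R,8''S) alcohol, 9''-O-TBS | COc1cc([C@@H](O)[C@H](CO[Si](C)(C)C(C)(C)C)Oc2ccc([C@@H]3OC[C@@H]4[C@H]3CO[C@H]4c3cc(OC)c(O[Si](C(C)C)(C(C)C)C(C)C)c(OC)c3)cc2OC)ccc1OCc1ccccc1 | intermediate
28 | 4''-O-benzyl derivative of the target | COc1cc([C@@H](O)[C@H](CO)Oc2ccc([C@@H]3OC[C@@H]4[C@H]3CO[C@H]4c3cc(OC)c(O)c(OC)c3)cc2OC)ccc1OCc1ccccc1 | intermediate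
29 | target, (7R,8S,7'R,8'S,7''R,8''S) | COc1cc([C@@H](O)[C@H](CO)Oc2ccc([C@@H]3OC[C@@H]4[C@H]3CO[C@H]4c3cc(OC)c(O)c(OC)c3)cc2OC)ccc1O | target

## Step count and risks

Total step count: 18.
Longest linear sequence: 17 steps from vanillin (steps 1 to 9 and 11 to 18). Step 10 is a one-step side branch.

**Step 3 (highest risk).**
- What may go wrong:
  - The electron-rich benzylidene malonate may take up the alkoxide too slowly, so that oligomerisation or isomerisation of the epoxide wins.
  - Enantiodiscrimination in the ring closure may be weak.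
  - The aryl/vinyl facial selectivity may be poor.
- The fallback sets out from aldehyde 2 and comes back at alcohol 8, so steps 2 to 5 are not needed.
- Furan-2(5H)-one takes up a vinyl group from potassium vinyltrifluoroborate in a rhodium-catalysed asymmetric conjugate addition ([Rh(cod)2]BF4 and BINAP of the hand that gives the R product). This gives (R)-4-vinyldihydrofuran-2(3H)-one F1.
- Its lithium enolate (LiN(SiMe3)2, THF, −78 °C) adds to 2 on the face away from the vinyl group and gives the trans aldol lactone F2 as a pair of carbinol epimers.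
- LiAlH4 opens the lactone to the triol F3.
- Catalytic camphorsulfonic acid in CH2Cl2 ionises the 4-alkoxybenzylic carbinol. The C9' hydroxyl closes ring 1 with the aryl group trans to C9, so both carbinol epimers converge on 8.
- The trans relation in the lactone becomes the cis relation of C9 and vinyl on ring 1, so C8 is secured as well.

**Step 4.**
- What may go wrong:
  - Protonation of the C8 enolate may show poor facial bias.
  - Equilibration to the 2,3-trans ester may be incomplete.
  - Ring 1 may open by retro-oxa-Michael elimination at high temperature.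
- The fallback sets out from cycloadduct 6 and comes back at silyl ether 14, leaving out steps 4 to 8. It therefore also avoids the regiochemical question of step 7.
- Ozonolysis of 6 (O3, CH2Cl2, −78 °C, then Me2S) gives the aldehyde diester F4.
- Purchased 4-bromo-2,6-dimethoxyphenol is silylated (TIPSCl, imidazole) to the aryl bromide F5 and turned with magnesium into the Grignard reagent F6.
- F6 adds to the aldehyde of F4 at −78 °C. On warming, the alkoxide can reach only the ester on its own face of ring 1 and closes the bicyclic lactone ester F7 (C7' epimers).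
- Demethylation and decarboxylation with LiI in boiling pyridine gives the lactone F8, in which C8 can only be protonated to the cis-fused bicycle.
- LiAlH4 gives the diol F9.
- Catalytic camphorsulfonic acid in CH2Cl2 at 0 °C closes ring 2 through the benzylic cation at C7' with the aryl group on the convex face, giving 14.

**Step 15.**
- What may go wrong: the activated, electron-rich benzylic alcohol may ionise in part, which erodes the inversion, or it may eliminate towards the enol ether.
- The fallback sets out from 25 and comes back at 27.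
- Dess–Martin periodinane (NaHCO3, CH2Cl2) gives the aryl ketone F10.
- Zn(BH4)2 in Et2O at −40 °C reduces it through the five-membered chelate of the carbonyl and aryloxy oxygens.
- Hydride arrives from the side of the C8'' hydrogen, which is the known chelation-controlled route to anti (erythro) 1,2-diol monoethers.

Further compounds
F1 | step 3 | (R)-4-vinyldihydrofuran-2(3H)-one | C=C[C@@H]1COC(=O)C1
F2 | step 3 | (3R,4S)-3-{[4-(benzyloxy)-3-methoxyphenyl](hydroxy)methyl}-4-vinyldihydrofuran-2(3H)-one, carbinol epimers | C=C[C@@H]1COC(=O)[C@H]1C(O)c1ccc(OCc2ccccc2)c(OC)c1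
F3 | step 3 | (2S,3S)-2-{[4-(benzyloxy)-3-methoxyphenyl](hydroxy)methyl}-3-vinylbutane-1,4-diol, carbinol epimers | C=C[C@H](CO)[C@@H](CO)C(O)c1ccc(OCc2ccccc2)c(OC)c1
F4 | step 4 | dimethyl (2S,4S)-2-[4-(benzyloxy)-3-methoxyphenyl]-4-formyltetrahydrofuran-3,3-dicarboxylate | COc1cc([C@@H]2OC[C@@H](C=O)C2(C(=O)OC)C(=O)OC)ccc1OCc1ccccc1
F5 | step 4 | (4-bromo-2,6-dimethoxyphenoxy)triisopropylsilane | COc1cc(Br)cc(OC)c1O[Si](C(C)C)(C(C)C)C(C)C
F6 | step 4 | 3,5-dimethoxy-4-(triisopropylsilyloxy)phenylmagnesium bromide | COc1cc([Mg]Br)cc(OC)c1O[Si](C(C)C)(C(C)C)C(C)C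
F7 | step 4 | bicyclic lactone ester (ring 2 as C8–C9(=O)–O–C7'(aryl)–C8', CO2Me on C8, C7' epimers) | COc1cc([C@@H]2OC[C@@H]3[C@@]2(C(=O)OC)C(=O)OC3c2cc(OC)c(O[Si](C(C)C)(C(C)C)C(C)C)c(OC)c2)ccc1OCc1ccccc1
F8 | step 4 | cis-fused C9 lactone (H on C8, C7' epimers) | COc1cc([C@@H]2OC[C@@H]3[C@H]2C(=O)OC3c2cc(OC)c(O[Si](C(C)C)(C(C)C)C(C)C)c(OC)c2)ccc1OCc1ccccc1
F9 | step 4 | diol with C9 hydroxymethyl and C7' aryl carbinol on ring 1 (C7' epimers) | COc1cc([C@@H]2OC[C@@H](C(O)c3cc(OC)c(O[Si](C(C)C)(C(C)C)C(C)C)c(OC)c3)[C@H]2CO)ccc1OCc1ccccc1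
F10 | step 15 | (8''S) C7'' aryl ketone, 9''-O-TBS | COc1cc(C(=O)[C@H](CO[Si](C)(C)C(C)(C)C)Oc2ccc([C@@H]3OC[C@@H]4[C@H]3CO[C@H]4c3cc(OC)c(O[Si](C(C)C)(C(C)C)C(C)C)c(OC)c3)cc2OC)ccc1OCc1ccccc1
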